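All constants are invented, and the outcome is calculated.

The constants below were what I had when I took over this flask, and I wrote this note for whoever came after me.

    catalyst intermediate C → free catalyst + target (k1 = 12 min⁻¹)
    free catalyst + target → free catalyst + over-reaction product (k2 = 18 M⁻¹ min⁻¹)
    catalyst intermediate B ⇌ by-product + catalyst intermediate C (K3 = 0.016 M, k3 = 7.4 min⁻¹)
    free catalyst + added ligand ⇌ idle complex, settled at all times (K4 = 9900 M⁻¹)
    substrate + free catalyst ⇌ catalyst intermediate A (K5 = 330 M⁻¹, k5 = 59000 M⁻¹ min⁻¹)
    coupling partner + catalyst intermediate A ⇌ catalyst intermediate B (K6 = 380 M⁻¹, k6 = 2700 M⁻¹ min⁻¹)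
    gas ⇌ coupling partner, rate k7*(csat - [coupling partner]) (k7 = 0.035 min⁻¹, csat = 4.1 mM)

substrate 0.010 M; gas 4.1 mM (held); free catalyst 1 mol%; added ligand 72 µM; time 12 min

- at the start none of coupling partner is dissolved
- run time (flask): 12 min

- how much target there is at 12 min, in percent of the substrate charged
- concentration of coupling partner in solution at 12 min, in percent of saturation

No coupling partner was dissolved at the start, so I followed it. With substrate and added ligand held at their charges, catalyst intermediate A, the resting state, took 65.8 % of the catalyst, and I kept that share constant. Intermediate B fell back at 7.11 min⁻¹ and went on at 7.4 min⁻¹, so half of what formed passed forward. Intermediate C had a half-life of 0.058 min, short against the run, so I counted what passed B as target. That gave an uptake coefficient of 0.0907 min⁻¹, the fraction of dissolved partner the catalyst carries onward each minute.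

The partner's balance was then linear. It rose exponentially, at the sum of transfer and uptake coefficients, 0.126 min⁻¹, towards 27.8 % of saturation. Integrating uptake over time gave target as uptake coefficient times plateau times the time less a lag, here 6.19 min. I told my successor to expect 21.7 % of saturation and 6.01 % target at 12 min. I also told them that transfer was the slower coefficient, so in my reckoning it was the rate-limiting step and the gas feed was the setting to watch.

The forecast gave 4.8 % (3.8 % to 6 %) and 23 % (19 % to 28 %), on the ground that “The gas supply is the bottleneck”; my target stood higher.

The flask gave 5.33 % target and 22.8 % of saturation at 12 min. Intermediate A there was 55.5 % of the catalyst, which puts the uptake coefficient at 0.0764 min⁻¹, still faster than transfer at 0.035 min⁻¹. For the neighbouring flask, read at 3.0 min, my coefficient gave 3.59 × 10⁻⁴ M partner and 0.518 % target. That flask held 3.58 × 10⁻⁴ M partner and 0.457 % target.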